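**Retrosynthetic overview**

- The (E)-propenal at C7 is cut back to an aryl aldehyde (Wittig), carried as a dioxolane. Locants used throughout: O1, C2 (trimethoxyphenyl), C3 (methyl), O4, C4a, C5 (OMe), C6, C7, C8, C8a.
- Feature the plan rests on: ring A has O4 on C4a, flanked by C5–OMe and C8a–O1, with the C7 side chain para to O4. Apart from what sits on the two flanking oxygens, ring A is symmetric about the O4–C4a···C7 axis, so it maps onto 3,5-dibromo-4-hydroxybenzaldehyde.
- Key disconnection: C8a–O1 (closes dioxane ring B) and C5–OCH3, both made as copper-catalysed aryl C–O couplings in one flask on the two equivalent bromides of a threo (1R,2R) aryloxy alcohol.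
- The alcohol comes from ethyl (S)-lactate: Mitsunobu inversion sets C3, a Weinreb ketone synthesis brings in ring C, and a Felkin–Anh reduction sets C2.
- Ring order: rings A and C are bought; ring B is the only ring formed (step 6).

Key step: step 6

Assumption: compounds 1, 2 and 6 are taken as commercial, and the benzodioxane locants given above are kept in all names, also where a substitutive name would number the ring the other way round.

**Route**

Step 1
Reactants: 1 ethyl (S)-lactate; 2 3,5-dibromo-4-hydroxybenzaldehyde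
Product: 3 ethyl (2R)-2-(2,6-dibromo-4-formylphenoxy)propanoate
Conditions: PPh3, DIAD, THF, 0 °C to rt
Reagents that add atoms: none
Why: Mitsunobu etherification; the strongly acidic phenol (two ortho bromines, para formyl) is a good pronucleophile, and SN2 displacement of the oxyphosphonium at the ester α-carbon should invert the (S)-lactate centre to the (R)-aryl ether that becomes C3.

Step 2
Reactants: 3 ethyl (2R)-2-(2,6-dibromo-4-formylphenoxy)propanoate
Product: 4 ethyl (2R)-2-[2,6-dibromo-4-(1,3-dioxolan-2-yl)phenoxy]propanoate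
Conditions: TMSOCH2CH2OTMS, cat. TMSOTf, CH2Cl2, −78 to −20 °C; pyridine quench
Reagents that add atoms: 1,2-bis(trimethylsilyloxy)ethane, C[Si](C)(C)OCCO[Si](C)(C)C
Why: Noyori acetalisation is aprotic and cold, so the ethyl ester is not transesterified and the α-centre is untouched; the dioxolane masks the aldehyde from the later organomagnesium and hydride reagents and removes the para acceptor that would activate ring A towards ipso attack in step 6.

Step 3
Reactants: 4 ethyl (2R)-2-[2,6-dibromo-4-(1,3-dioxolan-2-yl)phenoxy]propanoate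
Product: 5 (2R)-2-[2,6-dibromo-4-(1,3-dioxolan-2-yl)phenoxy]-N-methoxy-N-methylpropanamide
Conditions: MeNH(OMe)·HCl, iPrMgCl (2 equiv per amine salt, premixed), THF, −20 to 0 °C; then aq NH4Cl
Reagents that add atoms: N,O-dimethylhydroxylamine hydrochloride, CNOC.Cl
Why: Weinreb amide formation by aminolysis of the ester with the preformed chloromagnesium amide; no free Grignard reagent is left to attack the C–Br bonds, and lactate-type α-oxy esters are expected to keep their configuration at this temperature.

Step 4
Reactants: 5 (2R)-2-[2,6-dibromo-4-(1,3-dioxolan-2-yl)phenoxy]-N-methoxy-N-methylpropanamide; 6 5-bromo-1,2,3-trimethoxybenzene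
Product: 8 (2R)-2-[2,6-dibromo-4-(1,3-dioxolan-2-yl)phenoxy]-1-(3,4,5-trimethoxyphenyl)propan-1-one, via 3,4,5-trimethoxyphenylmagnesium bromide 7 (not isolated)
Conditions: 6, Mg, cat. I2, THF, 50 °C; then 5, THF, −20 to 0 °C; aq NH4Cl
Reagents that add atoms: magnesium, [Mg] (its atom stays in intermediate 7 and is lost on work-up)
Why: Weinreb ketone synthesis; the aryl Grignard reagent adds once to give a stable magnesium chelate that releases the ketone only on work-up, so no tertiary alcohol forms, the chelated adduct shields the α-centre from enolisation, and an aryl Grignard reagent should not exchange with the ring A bromides at this temperature.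

Step 5
Reactants: 8 (2R)-2-[2,6-dibromo-4-(1,3-dioxolan-2-yl)phenoxy]-1-(3,4,5-trimethoxyphenyl)propan-1-one
Product: 9 (1R,2R)-2-[2,6-dibromo-4-(1,3-dioxolan-2-yl)phenoxy]-1-(3,4,5-trimethoxyphenyl)propan-1-ol
Conditions: LiBH(s-Bu)3, THF, −78 °C; then NaOH, H2O2, 0 °C
Reagents that add atoms: none
Why: Felkin–Anh-controlled hydride reduction; the bulky, non-chelating borohydride should attack anti to the C–OAr bond and past the α-hydrogen, and the hindered, electron-poor 2,6-dibromoaryl ether oxygen disfavours chelation, so the (R)-centre at C2 should direct formation of the syn (threo) alcohol with C1 as R.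

Step 6
Reactants: 9 (1R,2R)-2-[2,6-dibromo-4-(1,3-dioxolan-2-yl)phenoxy]-1-(3,4,5-trimethoxyphenyl)propan-1-ol
Product: 11 (2R,3R)-7-(1,3-dioxolan-2-yl)-5-methoxy-3-methyl-2-(3,4,5-trimethoxyphenyl)-2,3-dihydro-1,4-benzodioxine, via 5-bromo benzodioxane 10 (not isolated)
Conditions: CuI, 1,10-phenanthroline, Cs2CO3, toluene, 110 °C; then NaOMe/MeOH, DMF, 110 °C, same flask
Reagents that add atoms: sodium methoxide, C[O-].[Na+]
Why: Both bonds form by Ullmann-type etherification, in which a phenanthroline-ligated alkoxide of monovalent copper adds oxidatively into an aryl C–Br bond to give an aryl alkoxide of trivalent copper that reductively eliminates the aryl ether. The closest known reactions are the copper-catalysed intramolecular O-arylation of 2-(2-bromoaryloxy)alkanols to 1,4-benzodioxanes and the CuI/NaOMe methoxylation of bromophenol ethers, here run back to back in one flask. Ring B closes as a six-membered ring when the tethered C1 alkoxide is joined to the ortho carbon (O1–C8a) through a seven-membered aryl copper alkoxide chelate. No stereocentre is created, and because both new bonds are made at aromatic carbon the C–O bonds at C1 and C2 of 9 are never broken, so the (1R,2R) threo alcohol should map onto the trans-(2R,3R) ring. The two bromides are equivalent by rotation about the O4–C4a bond, so the first coupling has no regiochemical choice, and adding methoxide only after the ring has closed prevents double methoxylation, leaving the single remaining bromide at C5 for the second coupling. The one selectivity the substrate must secure is that the aryl group stays on O4 instead of migrating to the benzylic alkoxide through an ipso spiro adduct, and this is favoured by the non-activating dioxolane at C7 and the non-polar solvent of the first stage.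

Step 7
Reactants: 11 (2R,3R)-7-(1,3-dioxolan-2-yl)-5-methoxy-3-methyl-2-(3,4,5-trimethoxyphenyl)-2,3-dihydro-1,4-benzodioxine
Product: 12 (2R,3R)-5-methoxy-3-methyl-2-(3,4,5-trimethoxyphenyl)-2,3-dihydro-1,4-benzodioxine-7-carbaldehyde
Conditions: 1 M aq HCl, THF, rt
Reagents that add atoms: water, O
Why: Acid-catalysed acetal hydrolysis; dilute acid at room temperature should cleave the aryl dioxolane while the aryl methyl ethers and the benzodioxane survive, and the trans ring is the more stable diastereomer, so C2 is not at risk.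

Step 8
Reactants: 12 (2R,3R)-5-methoxy-3-methyl-2-(3,4,5-trimethoxyphenyl)-2,3-dihydro-1,4-benzodioxine-7-carbaldehyde
Product: 13 (E)-3-[(2R,3R)-5-methoxy-3-methyl-2-(3,4,5-trimethoxyphenyl)-2,3-dihydro-1,4-benzodioxin-7-yl]prop-2-enal
Conditions: Ph3P=CHCHO (slight excess), toluene, 90 °C
Reagents that add atoms: (triphenylphosphoranylidene)acetaldehyde, O=CC=P(c1ccccc1)(c1ccccc1)c1ccccc1
Why: Wittig olefination with a stabilised formyl ylide should give the (E)-enal, and keeping the ylide near one equivalent limits a second homologation of the product.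

**Compound list**

1 | ethyl (S)-lactate | CCOC(=O)[C@H](C)O | starting material
2 | 3,5-dibromo-4-hydroxybenzaldehyde | O=Cc1cc(Br)c(O)c(Br)c1 | starting material
3 | ethyl (2R)-2-(2,6-dibromo-4-formylphenoxy)propanoate | CCOC(=O)[C@@H](C)Oc1c(Br)cc(C=O)cc1Br | intermediate
4 | ethyl (2R)-2-[2,6-dibromo-4-(1,3-dioxolan-2-yl)phenoxy]propanoate | CCOC(=O)[C@@H](C)Oc1c(Br)cc(C2OCCO2)cc1Br | intermediate
5 | (2R)-2-[2,6-dibromo-4-(1,3-dioxolan-2-yl)phenoxy]-N-methoxy-N-methylpropanamide | CON(C)C(=O)[C@@H](C)Oc1c(Br)cc(C2OCCO2)cc1Br | intermediate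
6 | 5-bromo-1,2,3-trimethoxybenzene | COc1cc(Br)cc(OC)c1OC | starting material
7 | 3,4,5-trimethoxyphenylmagnesium bromide | COc1cc([Mg]Br)cc(OC)c1OC | intermediate
8 | (2R)-2-[2,6-dibromo-4-(1,3-dioxolan-2-yl)phenoxy]-1-(3,4,5-trimethoxyphenyl)propan-1-one | COc1cc(C(=O)[C@@H](C)Oc2c(Br)cc(C3OCCO3)cc2Br)cc(OC)c1OC | intermediate
9 | (1R,2R)-2-[2,6-dibromo-4-(1,3-dioxolan-2-yl)phenoxy]-1-(3,4,5-trimethoxyphenyl)propan-1-ol | COc1cc([C@@H](O)[C@@H](C)Oc2c(Br)cc(C3OCCO3)cc2Br)cc(OC)c1OC | intermediate
10 | (2R,3R)-5-bromo-7-(1,3-dioxolan-2-yl)-3-methyl-2-(3,4,5-trimethoxyphenyl)-2,3-dihydro-1,4-benzodioxine | COc1cc([C@H]2Oc3cc(C4OCCO4)cc(Br)c3O[C@@H]2C)cc(OC)c1OC | intermediate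
11 | (2R,3R)-7-(1,3-dioxolan-2-yl)-5-methoxy-3-methyl-2-(3,4,5-trimethoxyphenyl)-2,3-dihydro-1,4-benzodioxine | COc1cc([C@H]2Oc3cc(C4OCCO4)cc(OC)c3O[C@@H]2C)cc(OC)c1OC | intermediate
12 | (2R,3R)-5-methoxy-3-methyl-2-(3,4,5-trimethoxyphenyl)-2,3-dihydro-1,4-benzodioxine-7-carbaldehyde | COc1cc([C@H]2Oc3cc(C=O)cc(OC)c3O[C@@H]2C)cc(OC)c1OC | intermediate
13 | (E)-3-[(2R,3R)-5-methoxy-3-methyl-2-(3,4,5-trimethoxyphenyl)-2,3-dihydro-1,4-benzodioxin-7-yl]prop-2-enal | COc1cc([C@H]2Oc3cc(/C=C/C=O)cc(OC)c3O[C@@H]2C)cc(OC)c1OC | target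

**Step count and risks**

Total step count: 8. Longest linear sequence: 8 steps (1 or 2 to 13); the ring C fragment 6 enters inside step 4.

Steps most likely to fail:

1. Step 6. O-arylation by the hindered secondary benzylic alkoxide may be slow, which would let hydrodebromination, aryl migration from O4 to the benzylic oxygen, or incomplete methoxylation of the electron-rich C5 bromide compete. The fallback sets out from 9 and comes back at 11, making the two C–O bonds in separate operations with palladium. Ring closure with Pd(OAc)2, 2-(di-tert-butylphosphino)-1,1'-binaphthyl and Cs2CO3 in toluene at 80 °C (zerovalent palladium inserts into one C–Br bond and the tethered alkoxide is eliminated reductively) would give bromide 10, which is isolated. Hydroxylation of the remaining bromide with Pd2(dba)3, tBuXPhos and KOH in dioxane/water at 100 °C would give (2R,3R)-7-(1,3-dioxolan-2-yl)-3-methyl-2-(3,4,5-trimethoxyphenyl)-2,3-dihydro-1,4-benzodioxin-5-ol F1. O-methylation with MeI and K2CO3 in acetone would then give 11.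

2. Step 5. Facial selectivity in the hydride addition may be poor, or partly chelation-directed, which would leave the erythro alcohol and after step 6 the cis ring. The fallback sets out from 8 and comes back at 9 by making the wrong C1 epimer on purpose and inverting it. Chelation-controlled reduction with Zn(BH4)2 in Et2O at 0 °C would give (1S,2R)-2-[2,6-dibromo-4-(1,3-dioxolan-2-yl)phenoxy]-1-(3,4,5-trimethoxyphenyl)propan-1-ol F2; any erythro alcohol separated after step 5 can be added to it. Mitsunobu inversion with 4-nitrobenzoic acid, PPh3 and DIAD in THF would give (1R,2R)-2-[2,6-dibromo-4-(1,3-dioxolan-2-yl)phenoxy]-1-(3,4,5-trimethoxyphenyl)propyl 4-nitrobenzoate F3. Methanolysis with K2CO3 in MeOH would release 9.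

3. Step 8. The product enal may be olefinated a second time to a dienal, and conversion of the electron-rich aldehyde may stay incomplete. The fallback sets out from 12 and comes back at 13 through the ester oxidation level. Horner–Wadsworth–Emmons reaction with triethyl phosphonoacetate and NaH in THF would give ethyl (E)-3-[(2R,3R)-5-methoxy-3-methyl-2-(3,4,5-trimethoxyphenyl)-2,3-dihydro-1,4-benzodioxin-7-yl]prop-2-enoate F4. Reduction with i-Bu2AlH in CH2Cl2 at −78 °C would give (E)-3-[(2R,3R)-5-methoxy-3-methyl-2-(3,4,5-trimethoxyphenyl)-2,3-dihydro-1,4-benzodioxin-7-yl]prop-2-en-1-ol F5. Allylic oxidation with MnO2 in CH2Cl2 would give 13.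

**Further compounds**

F1 | step 6 | (2R,3R)-7-(1,3-dioxolan-2-yl)-3-methyl-2-(3,4,5-trimethoxyphenyl)-2,3-dihydro-1,4-benzodioxin-5-ol | COc1cc([C@H]2Oc3cc(C4OCCO4)cc(O)c3O[C@@H]2C)cc(OC)c1OC
F2 | step 5 | (1S,2R)-2-[2,6-dibromo-4-(1,3-dioxolan-2-yl)phenoxy]-1-(3,4,5-trimethoxyphenyl)propan-1-ol | COc1cc([C@H](O)[C@@H](C)Oc2c(Br)cc(C3OCCO3)cc2Br)cc(OC)c1OC
F3 | step 5 | (1R,2R)-2-[2,6-dibromo-4-(1,3-dioxolan-2-yl)phenoxy]-1-(3,4,5-trimethoxyphenyl)propyl 4-nitrobenzoate | COc1cc([C@@H](OC(=O)c2ccc([N+](=O)[O-])cc2)[C@@H](C)Oc2c(Br)cc(C3OCCO3)cc2Br)cc(OC)c1OC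
F4 | step 8 | ethyl (E)-3-[(2R,3R)-5-methoxy-3-methyl-2-(3,4,5-trimethoxyphenyl)-2,3-dihydro-1,4-benzodioxin-7-yl]prop-2-enoate | COc1cc([C@H]2Oc3cc(/C=C/C(=O)OCC)cc(OC)c3O[C@@H]2C)cc(OC)c1OC
F5 | step 8 | (E)-3-[(2R,3R)-5-methoxy-3-methyl-2-(3,4,5-trimethoxyphenyl)-2,3-dihydro-1,4-benzodioxin-7-yl]prop-2-en-1-ol | COc1cc([C@H]2Oc3cc(/C=C/CO)cc(OC)c3O[C@@H]2C)cc(OC)c1OC
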